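## The problem

The target 14 is a 2-arylchromen-4-one, a flavonol 3-methyl ether. Ring A carries a free 5-hydroxyl and a 7-methoxy group, C3 a methoxy group, and ring B a 4'-O-prenyl ether. There is no stereocentre, so nothing has to be set or relayed in that sense. The tasks are to build the pyranone ring C between two benzene rings and to tell apart four similar oxygen functions: two methyl ethers (O3, O7), one free phenol (O5) and one allylic ether (O4'). The prenyl ether is the fragile group: strong acid adds to its trisubstituted alkene and cleaves the allyl–oxygen bond, and quinone or metal oxidants attack it. The 5-hydroxyl, in contrast, is shielded in the finished chromone by its hydrogen bond to the C4 carbonyl, which makes a late selective alkylation at O4' realistic. The feature that opens the plan lies around ring C: C4 is attached to C4a of a ring A whose two ortho oxygens (the future O5 and O1) are equivalent before ring closure, and C3 carries its methoxy group next to the aryl-bearing C2. Ring C can therefore be cut at C3–C4 and O1–C2 into a symmetric ring A aldehyde (C4 as the formyl carbon) and a ring B methoxymethyl ketone (C2 and C3 with the 3-methoxy group in place). The price is that C4 arrives as CH, one oxidation level below the carbonyl.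

## Retrosynthesis

**14 to 12 and 13.** The O4'–CH2 bond of the prenyl ether is cut first, giving the flavonol dimethyl ether 12 and prenyl bromide 13. This puts the only acid- and oxidant-sensitive group at the very end, after the acidic ring closure and the oxidation at C4. The alternative of carrying the prenyl group on ring B from the start would expose it to both. Compound 12 is simpler by five carbons and one alkene. The forward reaction must alkylate O4' and leave the chelated O5 alone.

**12 to 9.** The C4=O bond is removed, giving the flavylium chloride 9. No skeletal bond is cut; the carbonyl is traded for a C4–H in an aromatic pyrylium ring. What speaks for this is that 9 is available in one operation from two benzene building blocks. Keeping C4 at the carbonyl level would force an acyl-transfer construction from a ring A ketone with differentiated hydroxyls. The forward step is a net two-electron oxidation at C4 with oxygen supplied from the medium. It is planned through the C4 methanol adduct 10 and the 4-methoxyflavylium ion 11, and is the least secure point of the route.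

**9 to 2 and 7.** Ring C is cut at C3–C4 and at O1–C2, giving the aldehyde 2 and the ketone 7. They are expected to meet through the open retro-chalcone 8. A cut at C4–C4a (acylation of an unsymmetrical phloroglucinol monomethyl ether) would face a choice between two ring positions and give 5-methoxy/7-hydroxy isomers. The chosen cut uses an aldehyde whose two hydroxyls are equivalent. Each precursor is a monosubstituted or symmetric benzene of eight or nine carbons, and the 3-methoxy group is already on 7. The forward reaction must tolerate three free phenols and form one C–C and one C–O bond under dry acid.

**2 to 1.** The O–CH3 bond at the para oxygen is cut, leading to commercial 2,4,6-trihydroxybenzaldehyde 1. Formylation of a pre-methylated resorcinol would instead give mainly the unsymmetrical isomer. The forward step must methylate only the most acidic, non-chelated hydroxyl.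

**7 to 3 and 4.** The aryl–carbonyl bond is cut, giving the protected bromophenol 3 (through its Grignard reagent 5) and the methoxyacetic acid Weinreb amide 4. Methanolysis of a 4-hydroxyphenacyl bromide was considered and set aside. Alkoxide on an alpha-bromo ketone diverts to epoxy ethers and hydroxy ketals, and the phenoxide alkylates itself. Acylation of phenol itself would give ortho/para and O-acyl mixtures. The forward step forms the ketone 6 by single addition and releases the phenol in the acidic work-up.

## Roads not taken

**Alternative 1:** Ring C is cut at the C2=C3 double bond. A ring A ketone carrying an alpha-methoxy acyl phosphorane and two ortho 4-(prenyloxy)benzoate esters, A2, would be heated. The ylide carbon (future C3) attacks the neighbouring ester carbonyl (future C2), and loss of the phosphine oxide closes ring C as the 5-O-aroyl chromone A1. Saponification of that ester would give 14.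
- Merits: C4 is a carbonyl from the outset, the conditions are neutral so the prenyl ether can be present from the first step, and the symmetric bis-ester removes any regiochemical question.
- Weak points: the ylide is doubly stabilised and fully substituted, and must attack an ester carbonyl to form a tetrasubstituted enol ether, the least favourable case of an intramolecular ester Wittig closure. It has to be made by alpha-halogenation and phosphine displacement at a hindered 2,6-disubstituted aryl ketone. One of the two prenylated aroyl groups is discarded.
- Comparison: in oxidation-state economy and in compatibility with the prenyl group this road is better. The chosen plan sets against it its length (five steps against about eight), a ring closure established for this pairing of a 2-hydroxybenzaldehyde with a methoxymethyl ketone, and no sacrificial acyl group. Its own debt is the oxidation of 9 to 12.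

**Alternative 2:** Ring C is cut at C4a–C4, C4–C3 and O1–C2, with carbon monoxide A6 as C4. Zerovalent palladium (for example Pd(PPh3)4) would insert into the C–I bond of 2-iodo-5-methoxyresorcinol A4, take up A6 and couple with 1-(benzyloxy)-4-ethynylbenzene A5. The resulting ortho-hydroxyaryl ynone cyclises through either flanking hydroxyl to the 3-unsubstituted flavone A3.
- Merits: three bonds in one operation, C4 at the carbonyl level, and the same symmetry argument as in the chosen plan.
- Weak points: A3 has no oxygen at C3. The 3-methoxy group would have to be added by C3 hydroxylation of a 5-hydroxyflavone and methylation, a redox adjustment at least as awkward as the one avoided. The ynone can close 5-exo to an aurone as well as 6-endo. An electron-rich, doubly ortho-substituted aryl iodide with free phenols is a poor substrate for oxidative addition. The benzyl group must still be exchanged for prenyl.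
- Comparison: this road is more convergent in the ring-forming step and secure at C4, but it moves the redox problem from C4 to C3 and needs about three more steps. The chosen plan brings the 3-methoxy group in with 7 and leaves a single atom to adjust.

**Alternative 3:** Ring A, not ring C, is disconnected, at C4a–C5. The pyranone A8, a 2-aryl-3-methoxypyran-4-one with a CH2COCH2CO2Me chain at the future C8a, would be deprotonated to an extended dienolate whose C4a attacks the terminal ester. Claisen closure and enolisation give the 5,7-dihydroxyflavone A7, and selective 7-O-methylation would give 14.
- Merits: it follows the polyketide folding, every carbon is at its final oxidation level, the base-only conditions tolerate the prenyl ether, and the last methylation is reliable because the 7-hydroxyl is more acidic than the chelated 5-hydroxyl.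
- Weak points: the strategic bond sits in a phloroglucinol ring that can be bought, while A8 needs a multi-step synthesis through polyanion chemistry. The cyclisation competes with O-acylation, aldol closure onto the chain ketone and retro-Claisen cleavage.
- Comparison: on redox and protecting-group grounds this road is cleaner, but it spends most of its steps on a ring the chosen plan takes from commercial 1. The chosen plan accepts one uncertain oxidation in return for five steps.

Key step: step 3

Remark on the chemistry: compounds 3, 5, 6 and 10 are racemic at one acetal or benzylic carbon that does not reach the target; 14 has no stereocentre.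

## Route

Step 1
Reactants: 1 2,4,6-trihydroxybenzaldehyde
Product: 2 2,6-dihydroxy-4-methoxybenzaldehyde
Conditions: MeI (1.0 equiv), K2CO3 (1.0 equiv), DMF, 0 °C to rt
Reagents that add atoms: iodomethane, CI
Why: Williamson O-methylation under stoichiometric control; the 4-hydroxyl is the most acidic and the only one not engaged with or flanked by the formyl group, so one equivalent of mild base and MeI should alkylate the para oxygen first. The symmetric product keeps both ortho hydroxyls for step 3.

Step 2
Reactants: 3 2-(4-bromophenoxy)tetrahydro-2H-pyran (racemic); 4 N,2-dimethoxy-N-methylacetamide
Product: 7 1-(4-hydroxyphenyl)-2-methoxyethanone, via aryl Grignard reagent 5 (not isolated), via THP-protected ketone 6 (not isolated)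
Conditions: Mg, I2 (cat.), THF, reflux; then 4, 0 °C to rt; then HCl, MeOH, rt
Reagents that add atoms: none
Why: Weinreb ketone synthesis followed by acetal cleavage; the Grignard reagent 5 adds once to the N-methoxy-N-methylamide to give a magnesium chelate that collapses only on quench, so 6 is not over-added. Methanolic HCl then transfers the tetrahydropyranyl group to methanol and frees the phenol.

Step 3
Reactants: 2 2,6-dihydroxy-4-methoxybenzaldehyde; 7 1-(4-hydroxyphenyl)-2-methoxyethanone
Product: 9 5-hydroxy-2-(4-hydroxyphenyl)-3,7-dimethoxychromenylium chloride, via retro-chalcone 8 (not isolated)
Conditions: HCl (g), EtOAc, 0 °C, then rt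
Reagents that add atoms: hydrogen chloride, Cl
Why: Acid-mediated flavylium synthesis; the closest known reaction is the HCl condensation of 2-hydroxybenzaldehydes with aryl methyl or aryl methoxymethyl ketones to flavylium salts. HCl enolises 7 toward its only enolisable carbon, the methoxy-bearing CH2, and this enol adds to the protonated formyl carbon of 2; loss of water gives the retro-chalcone 8 and with it the C3–C4 double bond. Acid equilibrates the alkene geometry of 8 through the vinylogous oxocarbenium ion, so the isomer with ring A cis to the ketone is always available. One of the two equivalent ortho hydroxyls then attacks the protonated ketone carbon in a 6-exo-trig closure to a cyclic hemiketal, forming O1–C2, and a second dehydration aromatises ring C to the pyrylium ion. No stereocentre is created. The selectivity needed is regiochemical and is built into the partners: 2 is symmetric, so either hydroxyl gives the same salt and the other becomes the 5-hydroxyl, and 7 can enolise in one direction only. The 5-hydroxy, 7-methoxy and 4'-hydroxy donors stabilise the cation, and separation of the sparingly soluble chloride from ethyl acetate should draw the equilibria forward.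

Step 4
Reactants: 9 5-hydroxy-2-(4-hydroxyphenyl)-3,7-dimethoxychromenylium chloride
Product: 12 5-hydroxy-2-(4-hydroxyphenyl)-3,7-dimethoxy-4H-chromen-4-one (kumatakenin), via 4-methoxy-4H-chromene adduct 10 (not isolated), via 4-methoxyflavylium ion 11 (not isolated)
Conditions: NaOAc (1.1 equiv), MeOH, 0 °C; DDQ (1.1 equiv), 0 °C to rt; then H2O
Reagents that add atoms: water, O
Why: Proposed new method: with the HCl buffered by acetate, 9 should equilibrate in methanol with its C2 and C4 methanol adducts; only the C4 adduct 10 has a hydrogen that is benzylic, allylic to an enol ether and alpha to oxygen, so DDQ should abstract it as hydride (helped by the conjugated 4'-hydroxyl) to give the ion 11, which water hydrolyses at C4 to the chromen-4-one with release of methanol, while the unproductive C2 adduct drains back through the cation. The closest known reaction types are DDQ dehydrogenation of 4H-chromenes and flavenes to benzopyrylium ions, DDQ cleavage of benzylic ethers to carbonyl compounds, and hydrolysis of 4-alkoxyflavylium salts to flavones. The prenyl ether is added only afterwards because DDQ would cleave it.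

Step 5
Reactants: 12 5-hydroxy-2-(4-hydroxyphenyl)-3,7-dimethoxy-4H-chromen-4-one; 13 prenyl bromide (1-bromo-3-methylbut-2-ene)
Product: 14 5-hydroxy-3,7-dimethoxy-2-[4-(3-methylbut-2-enyloxy)phenyl]-4H-chromen-4-one
Conditions: 13 (1.1 equiv), K2CO3, acetone, reflux
Reagents that add atoms: none
Why: Williamson etherification; the 4'-hydroxyl is free and acidic (vinylogous to the C4 carbonyl), whereas the 5-hydroxyl is held in a six-membered hydrogen bond to that carbonyl and should not be alkylated by about one equivalent of bromide with a carbonate base. Direct SN2 displacement at the primary allylic carbon keeps the 3,3-dimethylallyl connectivity.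

## Compound list

1 | 2,4,6-trihydroxybenzaldehyde | O=Cc1c(O)cc(O)cc1O | starting material
2 | 2,6-dihydroxy-4-methoxybenzaldehyde | COc1cc(O)c(C=O)c(O)c1 | intermediate
3 | 2-(4-bromophenoxy)tetrahydro-2H-pyran (racemic) | Brc1ccc(OC2CCCCO2)cc1 | starting material
4 | N,2-dimethoxy-N-methylacetamide | COCC(=O)N(C)OC | starting material
5 | [4-(tetrahydro-2H-pyran-2-yloxy)phenyl]magnesium bromide (racemic, not isolated) | Br[Mg]c1ccc(OC2CCCCO2)cc1 | intermediate
6 | 2-methoxy-1-[4-(tetrahydro-2H-pyran-2-yloxy)phenyl]ethanone (racemic, not isolated) | COCC(=O)c1ccc(OC2CCCCO2)cc1 | intermediate
7 | 1-(4-hydroxyphenyl)-2-methoxyethanone | COCC(=O)c1ccc(O)cc1 | intermediate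
8 | (E)-3-(2,6-dihydroxy-4-methoxyphenyl)-1-(4-hydroxyphenyl)-2-methoxyprop-2-en-1-one (ring A cis to the ketone, not isolated) | COc1cc(O)c(/C=C(/OC)C(=O)c2ccc(O)cc2)c(O)c1 | intermediate
9 | 5-hydroxy-2-(4-hydroxyphenyl)-3,7-dimethoxychromenylium chloride | COc1cc(O)c2cc(OC)c(-c3ccc(O)cc3)[o+]c2c1.[Cl-] | intermediate
10 | 2-(4-hydroxyphenyl)-3,4,7-trimethoxy-4H-chromen-5-ol (racemic at C4, not isolated) | COc1cc(O)c2C(OC)C(OC)=C(-c3ccc(O)cc3)Oc2c1 | intermediate
11 | 5-hydroxy-2-(4-hydroxyphenyl)-3,4,7-trimethoxychromenylium chloride (not isolated) | COc1cc(O)c2c(OC)c(OC)c(-c3ccc(O)cc3)[o+]c2c1.[Cl-] | intermediate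
12 | 5-hydroxy-2-(4-hydroxyphenyl)-3,7-dimethoxy-4H-chromen-4-one (kumatakenin) | COc1cc(O)c2c(=O)c(OC)c(-c3ccc(O)cc3)oc2c1 | intermediate
13 | prenyl bromide (1-bromo-3-methylbut-2-ene) | CC(C)=CCBr | starting material
14 | 5-hydroxy-3,7-dimethoxy-2-[4-(3-methylbut-2-enyloxy)phenyl]-4H-chromen-4-one | COc1cc(O)c2c(=O)c(OC)c(-c3ccc(OCC=C(C)C)cc3)oc2c1 | target

## Step count and risks

Total step count: 5. Longest linear sequence: 4 steps (1 to 2 to 9 to 12 to 14; the branch from 3 through 7 is equally long).

**Step 4 (proposed new method, the riskiest step).**
- What may go wrong: the methanol adduct equilibrium may lie so far on the C2 side that hydride transfer from C4 is slow. DDQ may then oxidise the free phenols by one-electron steps and cause oxidative coupling. Hydrolysis of 11 may also be incomplete.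
- Fallback (known chemistry, from 9 back to 12): the established oxidation of 4-unsubstituted flavylium salts to flavones with Tl(NO3)3·3H2O in methanol. It changes how the C4 hydrogen is removed. Trivalent thallium adds to the C2=C3 enol ether of the methanol adduct, and departure of monovalent thallium with a 1,2-hydride shift from C4 leads to the same ion 11 and, after aqueous work-up, to 12. This makes no new compound (F0). It is held in reserve because this electrophilic metal can also attack the free 4'-phenol.

**Step 3 (key step).**
- What may go wrong: self-condensation of the electron-rich aldehyde. Its nucleophilic ring positions can attack the protonated formyl group of a second molecule, giving xanthylium-type oligomers, and this may outrun the slower enolisation of the alpha-methoxy ketone.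
- Fallback (from 2 back to 9): lower the nucleophilicity of ring A with an O-benzoyl group, the classical variant of this condensation. Compound 2 would be mono-benzoylated (BzCl, 1 equiv, pyridine, 0 °C) to 2-formyl-3-hydroxy-5-methoxyphenyl benzoate F1. Condensation of F1 with 7 under HCl in EtOAc would give 5-(benzoyloxy)-2-(4-hydroxyphenyl)-3,7-dimethoxychromenylium chloride F2. Cold aqueous NaOH under nitrogen followed by HCl would remove the benzoate and re-close the salt to 9.

**Step 1.**
- What may go wrong: over-methylation at a second oxygen before 1 is consumed, giving mixtures of mono- and dimethyl ethers that are hard to separate.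
- Fallback (from 1 back to 2): replace selective addition by exhaustive methylation and selective removal. Compound 1 would be permethylated (MeI in excess, K2CO3, acetone) to 2,4,6-trimethoxybenzaldehyde F3. Both methoxy groups ortho to the formyl group would then be cleaved by chelation-controlled demethylation with AlCl3 in CH2Cl2. The non-chelating para methoxy group should remain, giving 2.

**Step 5.**
- What may go wrong: loss of chemoselectivity under basic conditions, that is, partial alkylation of the chelated 5-hydroxyl or C-alkylation of the ring A phenoxide at C6 or C8.
- Fallback (from 12 back to 14): avoid the phenoxide altogether by Mitsunobu etherification with 3-methylbut-2-en-1-ol (PPh3, diisopropyl azodicarboxylate, THF, 0 °C to rt). This selects the more acidic, non-chelated 4'-hydroxyl as the pronucleophile and gives 14 directly (no new compound, F0).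

## Further compounds

F0 | step 4 | none | none
F1 | step 3 | 2-formyl-3-hydroxy-5-methoxyphenyl benzoate | COc1cc(O)c(C=O)c(OC(=O)c2ccccc2)c1
F2 | step 3 | 5-(benzoyloxy)-2-(4-hydroxyphenyl)-3,7-dimethoxychromenylium chloride | COc1cc(OC(=O)c2ccccc2)c2cc(OC)c(-c3ccc(O)cc3)[o+]c2c1.[Cl-]
F3 | step 1 | 2,4,6-trimethoxybenzaldehyde | COc1cc(OC)c(C=O)c(OC)c1
F0 | step 5 | none | none
A1 | alternative 1 | 3,7-dimethoxy-2-[4-(3-methylbut-2-enyloxy)phenyl]-4-oxo-4H-chromen-5-yl 4-(3-methylbut-2-enyloxy)benzoate | COc1cc(OC(=O)c2ccc(OCC=C(C)C)cc2)c2c(=O)c(OC)c(-c3ccc(OCC=C(C)C)cc3)oc2c1
A2 | alternative 1 | 5-methoxy-2-[methoxy(triphenylphosphoranylidene)acetyl]-1,3-phenylene bis[4-(3-methylbut-2-enyloxy)benzoate] | COc1cc(OC(=O)c2ccc(OCC=C(C)C)cc2)c(C(=O)C(OC)=P(c2ccccc2)(c2ccccc2)c2ccccc2)c(OC(=O)c2ccc(OCC=C(C)C)cc2)c1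
A3 | alternative 2 | 2-[4-(benzyloxy)phenyl]-5-hydroxy-7-methoxy-4H-chromen-4-one | COc1cc(O)c2c(=O)cc(-c3ccc(OCc4ccccc4)cc3)oc2c1
A4 | alternative 2 | 2-iodo-5-methoxybenzene-1,3-diol | COc1cc(O)c(I)c(O)c1
A5 | alternative 2 | 1-(benzyloxy)-4-ethynylbenzene | C#Cc1ccc(OCc2ccccc2)cc1
A6 | alternative 2 | carbon monoxide | [C-]#[O+]
A7 | alternative 3 | 5,7-dihydroxy-3-methoxy-2-[4-(3-methylbut-2-enyloxy)phenyl]-4H-chromen-4-one | COc1c(-c2ccc(OCC=C(C)C)cc2)oc2cc(O)cc(O)c2c1=O
A8 | alternative 3 | methyl 4-{5-methoxy-6-[4-(3-methylbut-2-enyloxy)phenyl]-4-oxo-4H-pyran-2-yl}-3-oxobutanoate | COC(=O)CC(=O)Cc1cc(=O)c(OC)c(-c2ccc(OCC=C(C)C)cc2)o1
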